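**Plan**

- Retrosynthesis: cut the C11 and C4 esters, then the oxepane C3–O bond together with the C4–O bond (a 3,4-epoxide opened by the C16 hydroxyl), the C7=C19 methylene (Wittig) and the C5–C6 bond of the nine-membered oxonane (retro-Claisen), which leads back to a seven-membered 2-methylene-1,4-dioxepane. That ring is cut at O–C7 (alkyne hydroalkoxylation), C3–C4 (vinyl Grignard), C8–C9 (propargylation), C9–C10 (carbonylation) and C1–C2/C14–C15 (conjugate addition–aldol).
- Forward order of rings: cyclohexane (from (S)-pulegone) → γ-lactone, then tetrahydrofuran (C2–O–C9) → temporary seven-membered dioxepane (O(thf), C2, C3, O, C7, C8, C9) → nine-membered oxonane by two-atom ring expansion → oxepane (C3–O–C16).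
- Enabling feature: the C2–O–C9 tetrahydrofuran bridge holds the C3 carbinol (carrying the vinyl group C4=C5) and the C9 propargyl arm (C8, C7≡C6) cis. An O–C7 bond therefore gives an allyl vinyl ether C6=C7–O–C3–C4=C5, whose [3,3] shift inserts C4–C5–C6 into the ring and leaves a C7 ketone (future C7=C19) and a C3=C4 alkene (future C3 ether and C4 acetate).
- Stereochemistry: C12 from (S)-pulegone; C14 and C1 by trans-selective cuprate addition/aldol; C10 by borylation–protonation to the cis-fused lactone; C2 as the thermodynamic 2-acetyl tetrahydrofuran; C9 by convex-face addition to an oxocarbenium ion; C15 by hydroboration; C3 and C4 by face-selective epoxidation of the Z-alkene and invertive opening at C3; C11 by late ketone reduction; the side-chain centre from (R)-2-hydroxyoctanoic acid.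

Key step: step 17

Remark: atoms carry the usual asbestinin numbers (C1/C10 ring fusion, C2–O–C9 tetrahydrofuran with oxygen "O(thf)", C3–O–C16 oxepane, C7=C19, C18 on C3, C17 on C15, C20 on C12); (S)-(−)-pulegone, tiglic aldehyde and (R)-2-hydroxyoctanoic acid are taken as purchasable.

Step 1
Reactants: 1 (S)-(−)-pulegone
Product: 2 (S)-pulegone oxide (both epoxide diastereomers)
Conditions: 30% H2O2, NaOH (cat.), MeOH, 0 → 23 °C
Reagents that add atoms: hydrogen peroxide, OO
Why: Weitz–Scheffer nucleophilic epoxidation of the enone should proceed cleanly, and the configuration at the spiro carbon is irrelevant because that carbon is lost in step 2.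

Step 2
Reactants: 2 (S)-pulegone oxide
Product: 3 (5S)-5-methyl-2-(phenylsulfanyl)cyclohexan-1-one (both C2 epimers)
Conditions: PhSH, NaH (cat.), THF, reflux
Reagents that add atoms: thiophenol, Sc1ccccc1
Why: thiolate opening of the epoxide α to the carbonyl followed by retro-aldol loss of acetone is the established way from pulegone to a 2-sulfanyl-5-methylcyclohexanone and leaves the methyl-bearing centre untouched.

Step 3
Reactants: 3 (5S)-5-methyl-2-(phenylsulfanyl)cyclohexan-1-one
Product: 5 (S)-5-methylcyclohex-2-en-1-one, via sulfoxide 4 (not isolated)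
Conditions: mCPBA, CH2Cl2, −78 °C; then PhMe, 110 °C
Reagents that add atoms: none
Why: sulfide oxidation and thermal syn-elimination of the α-sulfinyl ketone should give the conjugated enone regiospecifically, the C5 methyl centre (future C12) being remote from the reacting atoms.

Step 4
Reactants: 5 (S)-5-methylcyclohex-2-en-1-one; 6 (E)-2-methylbut-2-enal (tiglic aldehyde)
Product: 8 (2S,3S,5S)-2-[(1R,2E)-1-hydroxy-2-methylbut-2-en-1-yl]-5-methyl-3-(prop-1-en-2-yl)cyclohexan-1-one, via bromomagnesium enolate 7 (not isolated)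
Conditions: CH2=C(CH3)MgBr, CuBr·SMe2 (10 mol %), THF, −40 °C; then 6, −78 °C; aq. NH4Cl
Reagents that add atoms: isopropenylmagnesium bromide, C=C(C)[Mg]Br
Why: copper-catalysed conjugate addition should occur anti to the ring methyl (trans-3,5, sets C14), the regiodefined enolate should add to the aldehyde anti to the new isopropenyl group (sets C1), and the chair Zimmerman–Traxler aldol of the cyclic E-enolate should favour the anti adduct (C2, which is in any case re-equilibrated in step 14).

Step 5
Reactants: 8 aldol adduct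
Product: 9 triethylsilyl ether of 8
Conditions: Et3SiCl, imidazole, DMF, 0 → 23 °C
Reagents that add atoms: chlorotriethylsilane, CC[Si](Cl)(CC)CC
Why: routine silylation of the secondary allylic alcohol blocks retro-aldol cleavage during the enolisation of step 6.

Step 6
Reactants: 9 silyl ether
Product: 10 enol triflate (C10=C11) of 9
Conditions: KN(SiMe3)2, THF, −78 °C; PhNTf2, −78 → 0 °C
Reagents that add atoms: N-phenylbis(trifluoromethanesulfonimide), O=S(=O)(N(c1ccccc1)S(=O)(=O)C(F)(F)F)C(F)(F)F
Why: kinetic deprotonation should take place at the unhindered C11 methylene and not at the branched C1 methine, and O-sulfonylation of the enolate then fixes the C10=C11 double bond.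

Step 7
Reactants: 10 enol triflate
Product: 11 methyl cyclohex-1-ene-1-carboxylate (C9 ester on C10=C11; C1, C2, C12, C14 as in 8)
Conditions: Pd(PPh3)4 (5 mol %), CO (1 atm), Et3N, MeOH/DMF, 60 °C
Reagents that add atoms: carbon monoxide, [C-]#[O+]; methanol, CO
Why: oxidative addition of zerovalent palladium to the enol triflate, CO insertion and methanolysis (alkoxycarbonylation) should install C9 without touching the isolated alkenes or the silyl ether.

Step 8
Reactants: 11 unsaturated ester
Product: 12 α-alkylidene γ-lactone (C9(=O)–O(thf)–C2 ring; C10=C11)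
Conditions: PPTS (cat.), MeOH, 23 °C; then PhMe, 60 °C
Reagents that add atoms: none
Why: mild acid methanolysis of the triethylsilyl ether frees the C2 hydroxyl, which should lactonise onto the neighbouring ester carbonyl (5-exo-trig) in preference to a 5-endo conjugate addition.

Step 9
Reactants: 12 unsaturated lactone
Product: 13 cis-fused C11-pinacolboryl γ-lactone (H1 and H10 cis; boron trans to the C12 methyl)
Conditions: CuCl (5 mol %), NaOtBu (10 mol %), Xantphos (5 mol %), B2pin2, MeOH (2 equiv), THF, 23 °C
Reagents that add atoms: bis(pinacolato)diboron, CC1(C)OB(B2OC(C)(C)C(C)(C)O2)OC1(C)C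
Why: copper-catalysed conjugate borylation should add boron to C11 anti to the adjacent methyl, and protonation of the lactone enolate on the face of H1 (opposite to C14) should give the cis ring fusion at C10, which as the α-centre of a lactone can also be equilibrated; the C11 configuration is inconsequential because it is reset in step 24.

Step 10
Reactants: 13 boryl lactone
Product: 15 diol lactone (C11–OH, C16–OH; 15S), via B-alkyl-9-BBN adduct 14 (not isolated)
Conditions: 9-BBN, THF, 0 → 23 °C; then NaBO3·4H2O, THF/H2O, 23 °C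
Reagents that add atoms: sodium perborate, [Na+].[O-]OB=O
Why: 9-BBN should hydroborate only the 1,1-disubstituted isopropenyl group (the trisubstituted alkene and the lactone being inert), attacking the rotamer with H14 eclipsing the alkene from the side of C13 and away from the substituted C1, which corresponds to 15S, and perborate then oxidises both C–B bonds with retention without eliminating the β-oxygenated lactone; the minor C15 epimer should be separable.

Step 11
Reactants: 15 diol lactone
Product: 16 11,16-bis(tert-butyldimethylsilyl) ether of 15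
Conditions: tBuMe2SiOTf, 2,6-lutidine, CH2Cl2, −78 → 0 °C
Reagents that add atoms: tert-butyldimethylsilyl trifluoromethanesulfonate, CC(C)(C)[Si](C)(C)OS(=O)(=O)C(F)(F)F
Why: standard silylation under weakly basic conditions should protect both alcohols and avoid β-elimination of the C11 oxygen.

Step 12
Reactants: 16 bis-silyl lactone
Product: 18 lactol acetate (C9–OAc, both anomers), via diisobutylaluminium lactolate 17 (not isolated)
Conditions: iBu2AlH, CH2Cl2, −78 °C; then Ac2O, pyridine, DMAP, −78 → 0 °C
Reagents that add atoms: acetic anhydride, CC(=O)OC(C)=O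
Why: one-pot reductive acetylation traps the aluminium hemiacetal before ring opening and should give the oxocarbenium precursor without over-reduction.

Step 13
Reactants: 18 lactol acetate
Product: 19 C9-propargyl tetrahydrofuran (9R; C3 and C8 cis on the tetrahydrofuran)
Conditions: Bu3SnCH=C=CH2, BF3·OEt2, CH2Cl2, −78 → −40 °C
Reagents that add atoms: allenyltributylstannane, C=C=C[Sn](CCCC)(CCCC)CCCC
Why: the allenylstannane should add (SE2') to the bicyclic oxocarbenium ion from the convex face, opposite to the cis-fused cyclohexane, which places the propargyl group on C9 in the target configuration.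

Step 14
Reactants: 19 propargyl compound
Product: 20 C2-acetyl tetrahydrofuran (C3 methyl ketone; acetyl trans to C14 on the ring)
Conditions: OsO4 (2 mol %), NaIO4, 2,6-lutidine, dioxane/H2O, 23 °C; then DBU (cat.), CH2Cl2, 23 °C
Reagents that add atoms: sodium periodate, [Na+].[O-]I(=O)(=O)=O
Why: Lemieux–Johnson cleavage should cut the only alkene and spare the terminal alkyne, and base equilibration at the now enolisable C2 should converge any C2 epimer on the more stable exo acetyl isomer (2,3-trans on the tetrahydrofuran).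

Step 15
Reactants: 20 methyl ketone
Product: 21 (3R)-tertiary allylic alcohol (C3 bearing OH, CH3 and vinyl C4=C5)
Conditions: CH2=CHMgBr (3 equiv), MgBr2·OEt2, CH2Cl2/THF, −78 °C; aq. NH4Cl
Reagents that add atoms: vinylmagnesium bromide, C=C[Mg]Br
Why: Cram-chelate addition (magnesium bridging the ketone oxygen and O(thf)) should deliver the vinyl group from the H2 face, giving the C3 epimer whose vinyl group lies on the O(thf) side as step 17 requires; one equivalent of reagent is consumed by the acetylenic C–H, which is restored on work-up.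

Step 16
Reactants: 21 tertiary alcohol
Product: 22 bridged 2-methylene-1,4-dioxepane (ring O(thf)–C2–C3–O–C7–C8–C9 with exocyclic C7=C6)
Conditions: Ph3PAuNTf2 (5 mol %), 4 Å molecular sieves, CH2Cl2, 0 → 23 °C; Et3N quench, filtration through basic alumina
Reagents that add atoms: none
Why: cationic monovalent gold should activate the terminal alkyne for Markovnikov 7-exo-dig addition of the C3 hydroxyl (alkynol cycloisomerisation), the cis arrangement of the two arms on the tetrahydrofuran offsetting the less common ring size.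

Step 17
Reactants: 22 bridged 2-methylene-1,4-dioxepane
Product: 23 (3Z)-oxonen-7-one (nine-membered ring O(thf)–C2–C3=C4–C5–C6–C7(=O)–C8–C9)
Conditions: PhMe (degassed, base-washed glass), 130 °C, sealed tube
Reagents that add atoms: none
Why: A concerted [3,3]-sigmatropic (Claisen) shift of the allyl vinyl ether C6=C7–O–C3–C4=C5 forms the C5–C6 bond and breaks the C3–O bond, so that the seven-membered ring O(thf)–C2–C3–O–C7–C8–C9 loses its second oxygen to the C7 carbonyl, gains C4, C5 and C6, and becomes the nine-membered oxonane ring. The closest known reaction type is the ring-expanding Claisen rearrangement of 2-methylene-vinyl cyclic ethers to medium-ring 4-cycloalkenones, including bridged 2-methylene-1,4-dioxepanes that give oxonenones. The nine-membered ring is not closed in a Baldwin sense but arises by this two-atom ring expansion through a six-centre boat- or chair-like transition state in which the new bond is made on the O(thf) side of the bridged dioxepane, the side on which step 15 has placed the vinyl group. No sp3 stereocentre is created (C3 becomes trigonal, so its configuration only steers the reaction), and the one new stereo-element, the C3=C4 geometry, should be Z because the short tether C8–C9–O(thf) holds C2 and C7 on the same side of the transition state. The step needs the [3,3] path to win over ionisation or [1,3] shift of the tertiary allylic ether, which the non-polar, acid-free thermal conditions should secure, and the existing centres are untouched by a pericyclic process.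

Step 18
Reactants: 23 oxonenone
Product: 24 7-methylene diene (C7=C19 and Z-C3=C4; 11,16-bis-silyl ether)
Conditions: Ph3PCH3Br, KOtBu, THF, 0 → 23 °C
Reagents that add atoms: methyltriphenylphosphonium bromide, C[P+](c1ccccc1)(c1ccccc1)c1ccccc1.[Br-]
Why: Wittig methylenation of the unhindered C7 ketone should be faster than enolisation toward C8, and no ester is yet present.

Step 19
Reactants: 24 bis-silyl diene
Product: 25 C16 primary alcohol (C11 silyl ether retained)
Conditions: CSA (10 mol %), MeOH/CH2Cl2, 0 °C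
Reagents that add atoms: none
Why: acid methanolysis should remove the primary silyl ether much faster than the hindered secondary one at C11, and must precede epoxidation because the epoxide would not survive these conditions.

Step 20
Reactants: 25 hydroxy diene
Product: 27 tetracyclic oxepane 4-alcohol (3R,4S; C11 silyl ether), via 3,4-epoxide 26 (not isolated)
Conditions: mCPBA, CH2Cl2, −20 → 0 °C; then CSA (10 mol %), 23 °C
Reagents that add atoms: 3-chloroperoxybenzoic acid, OOC(=O)c1cccc(Cl)c1
Why: the peracid should prefer the trisubstituted Z-alkene over the 1,1-disubstituted one and attack its face anti to C1 (allylic centre C2), and acid then lets the C16 hydroxyl, which can only reach C3 from the C1 side, open the epoxide at the tertiary carbon with inversion (7-exo), closing the oxepane and leaving the C4 hydroxyl on the retained C–O bond, so that anti addition across the Z-alkene gives 3R,4S.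

Step 21
Reactants: 27 oxepane alcohol
Product: 28 4-acetate
Conditions: Ac2O, Et3N, DMAP (cat.), CH2Cl2, 23 °C
Reagents that add atoms: acetic anhydride, CC(=O)OC(C)=O
Why: routine DMAP-catalysed acetylation of the only free hydroxyl.

Step 22
Reactants: 28 acetate silyl ether
Product: 29 C11 alcohol (C11 epimeric to the target)
Conditions: HF·pyridine, pyridine/THF, 0 → 23 °C
Reagents that add atoms: none
Why: buffered fluoride desilylation should free the C11 hydroxyl without cleaving the acetate or isomerising the exocyclic alkene.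

Step 23
Reactants: 29 C11 alcohol
Product: 30 C11 ketone
Conditions: Dess–Martin periodinane, CH2Cl2, 0 → 23 °C
Reagents that add atoms: none
Why: neutral periodinane oxidation should give the ketone without epimerising the axial substituents at C10 and C12.

Step 24
Reactants: 30 C11 ketone
Product: 31 C11 alcohol (11S, target configuration)
Conditions: NaBH4, MeOH, −40 °C
Reagents that add atoms: none
Why: hydride should attack C11 from the face opposite to the two flanking substituents (C9 on C10 and the methyl on C12, both on the same face), giving the hydroxyl cis to them, and at low temperature the acetate and the enolisable α-centres should survive.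

Step 25
Reactants: 32 (R)-2-hydroxyoctanoic acid
Product: 34 (R)-2-(tert-butyldimethylsilyloxy)octanoic acid, via bis-silyl derivative 33 (not isolated)
Conditions: tBuMe2SiCl, imidazole, DMF, 23 °C; then AcOH/THF/H2O, 23 °C
Reagents that add atoms: tert-butyldimethylsilyl chloride, CC(C)(C)[Si](C)(C)Cl
Why: exhaustive silylation followed by selective hydrolysis of the far more labile silyl ester is the standard way to a 2-silyloxy acid and does not touch the stereocentre.

Step 26
Reactants: 31 C11 alcohol; 34 (R)-2-(tert-butyldimethylsilyloxy)octanoic acid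
Product: 35 silyl-protected target
Conditions: DCC, DMAP, CH2Cl2, 0 → 23 °C
Reagents that add atoms: none
Why: Steglich esterification should acylate the equatorial C11 hydroxyl, and the α-silyloxy acid is not prone to epimerisation under these conditions.

Step 27
Reactants: 35 silyl-protected target
Product: 36 CNP0132024.3 (target)
Conditions: HF·pyridine, THF, 0 → 23 °C
Reagents that add atoms: none
Why: fluoride desilylation of the α-silyloxy ester should leave both esters, the ethers and the exocyclic alkene intact.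

**Compound list**

1 | (S)-(−)-pulegone | C[C@H]1CCC(=C(C)C)C(=O)C1 | starting material
2 | (S)-pulegone oxide (epoxide diastereomers) | C[C@H]1CCC2(OC2(C)C)C(=O)C1 | intermediate
3 | (5S)-5-methyl-2-(phenylsulfanyl)cyclohexan-1-one | C[C@H]1CCC(Sc2ccccc2)C(=O)C1 | intermediate
4 | (5S)-5-methyl-2-(phenylsulfinyl)cyclohexan-1-one | C[C@H]1CCC(S(=O)c2ccccc2)C(=O)C1 | intermediate
5 | (S)-5-methylcyclohex-2-en-1-one | C[C@H]1CC=CC(=O)C1 | intermediate
6 | (E)-2-methylbut-2-enal (tiglic aldehyde) | C/C=C(\C)C=O | starting material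
7 | bromomagnesium (3S,5S)-5-methyl-3-(prop-1-en-2-yl)cyclohex-1-en-1-olate | C=C(C)[C@H]1C[C@H](C)CC(O[Mg]Br)=C1 | intermediate
8 | (2S,3S,5S)-2-[(1R,2E)-1-hydroxy-2-methylbut-2-en-1-yl]-5-methyl-3-(prop-1-en-2-yl)cyclohexan-1-one | C=C(C)[C@H]1C[C@H](C)CC(=O)[C@@H]1[C@@H](O)/C(C)=C/C | intermediate
9 | triethylsilyl ether of 8 | C=C(C)[C@H]1C[C@H](C)CC(=O)[C@@H]1[C@@H](O[Si](CC)(CC)CC)/C(C)=C/C | intermediate
10 | enol triflate (C10=C11) of 9 | C=C(C)[C@H]1C[C@H](C)C=C(OS(=O)(=O)C(F)(F)F)[C@@H]1[C@@H](O[Si](CC)(CC)CC)/C(C)=C/C | intermediate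
11 | methyl cyclohexenecarboxylate (C9 ester, C2 silyl ether) | C=C(C)[C@H]1C[C@H](C)C=C(C(=O)OC)[C@@H]1[C@@H](O[Si](CC)(CC)CC)/C(C)=C/C | intermediate
12 | α-alkylidene γ-lactone (C10=C11) | C=C(C)[C@H]1C[C@H](C)C=C2C(=O)O[C@@H](/C(C)=C/C)[C@H]12 | intermediate
13 | cis-fused C11-pinacolboryl lactone | C=C(C)[C@H]1C[C@H](C)[C@@H](B2OC(C)(C)C(C)(C)O2)[C@@H]2C(=O)O[C@@H](/C(C)=C/C)[C@H]12 | intermediate
14 | C16 B-alkyl-9-BBN adduct of 13 | B5(C[C@@H](C)[C@H]1C[C@H](C)[C@@H](B2OC(C)(C)C(C)(C)O2)[C@@H]2C(=O)O[C@@H](/C(C)=C/C)[C@H]12)C6CCCC5CCC6 | intermediate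
15 | diol lactone (C11–OH trans to C12 methyl; C16–OH; 15S) | OC[C@@H](C)[C@H]1C[C@H](C)[C@@H](O)[C@@H]2C(=O)O[C@@H](/C(C)=C/C)[C@H]12 | intermediate
16 | 11,16-bis(tert-butyldimethylsilyl) ether of 15 | CC(C)(C)[Si](C)(C)OC[C@@H](C)[C@H]1C[C@H](C)[C@@H](O[Si](C)(C)C(C)(C)C)[C@@H]2C(=O)O[C@@H](/C(C)=C/C)[C@H]12 | intermediate
17 | diisobutylaluminium lactolate of 16 | CC(C)(C)[Si](C)(C)OC[C@@H](C)[C@H]1C[C@H](C)[C@@H](O[Si](C)(C)C(C)(C)C)[C@@H]2C(O[Al](CC(C)C)CC(C)C)O[C@@H](/C(C)=C/C)[C@H]12 | intermediate
18 | lactol acetate (C9–OAc, anomers) | CC(C)(C)[Si](C)(C)OC[C@@H](C)[C@H]1C[C@H](C)[C@@H](O[Si](C)(C)C(C)(C)C)[C@@H]2C(OC(C)=O)O[C@@H](/C(C)=C/C)[C@H]12 | intermediate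
19 | C9-propargyl tetrahydrofuran | CC(C)(C)[Si](C)(C)OC[C@@H](C)[C@H]1C[C@H](C)[C@@H](O[Si](C)(C)C(C)(C)C)[C@@H]2[C@@H](CC#C)O[C@@H](/C(C)=C/C)[C@H]12 | intermediate
20 | C2-acetyl tetrahydrofuran (C3 methyl ketone) | CC(C)(C)[Si](C)(C)OC[C@@H](C)[C@H]1C[C@H](C)[C@@H](O[Si](C)(C)C(C)(C)C)[C@@H]2[C@@H](CC#C)O[C@@H](C(C)=O)[C@H]12 | intermediate
21 | (3R)-tertiary allylic alcohol | CC(C)(C)[Si](C)(C)OC[C@@H](C)[C@H]1C[C@H](C)[C@@H](O[Si](C)(C)C(C)(C)C)[C@@H]2[C@@H](CC#C)O[C@@H]([C@](C)(O)C=C)[C@H]12 | intermediate
22 | bridged 2-methylene-1,4-dioxepane | CC(C)(C)[Si](C)(C)OC[C@@H](C)[C@H]1C[C@H](C)[C@@H](O[Si](C)(C)C(C)(C)C)[C@@H]2[C@H]3CC(=C)O[C@](C)(C=C)[C@H](O3)[C@H]12 | intermediate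
23 | (3Z)-oxonen-7-one | CC(C)(C)[Si](C)(C)OC[C@@H](C)[C@H]1C[C@H](C)[C@@H](O[Si](C)(C)C(C)(C)C)[C@@H]2[C@H]3CC(=O)CC/C=C(C)\[C@H](O3)[C@H]12 | intermediate
24 | 7-methylene diene (bis-silyl ether) | CC(C)(C)[Si](C)(C)OC[C@@H](C)[C@H]1C[C@H](C)[C@@H](O[Si](C)(C)C(C)(C)C)[C@@H]2[C@H]3CC(=C)CC/C=C(C)\[C@H](O3)[C@H]12 | intermediate
25 | C16 primary alcohol | OC[C@@H](C)[C@H]1C[C@H](C)[C@@H](O[Si](C)(C)C(C)(C)C)[C@@H]2[C@H]3CC(=C)CC/C=C(C)\[C@H](O3)[C@H]12 | intermediate
26 | 3,4-epoxide of 25 | OC[C@@H](C)[C@H]1C[C@H](C)[C@@H](O[Si](C)(C)C(C)(C)C)[C@@H]2[C@H]3CC(=C)CC[C@@H]4O[C@]4(C)[C@H](O3)[C@H]12 | intermediate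
27 | tetracyclic oxepane 4-alcohol (C11 silyl ether) | C=C1CC[C@H](O)[C@@]2(C)OC[C@@H](C)[C@H]3C[C@H](C)[C@@H](O[Si](C)(C)C(C)(C)C)[C@H]4[C@@H]3[C@H]2O[C@@H]4C1 | intermediate
28 | 4-acetate of 27 | C=C1CC[C@H](OC(C)=O)[C@@]2(C)OC[C@@H](C)[C@H]3C[C@H](C)[C@@H](O[Si](C)(C)C(C)(C)C)[C@H]4[C@@H]3[C@H]2O[C@@H]4C1 | intermediate
29 | 11-epi C11 alcohol | C=C1CC[C@H](OC(C)=O)[C@@]2(C)OC[C@@H](C)[C@H]3C[C@H](C)[C@@H](O)[C@H]4[C@@H]3[C@H]2O[C@@H]4C1 | intermediate
30 | C11 ketone | C=C1CC[C@H](OC(C)=O)[C@@]2(C)OC[C@@H](C)[C@H]3C[C@H](C)C(=O)[C@H]4[C@@H]3[C@H]2O[C@@H]4C1 | intermediate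
31 | (11S)-C11 alcohol | C=C1CC[C@H](OC(C)=O)[C@@]2(C)OC[C@@H](C)[C@H]3C[C@H](C)[C@H](O)[C@H]4[C@@H]3[C@H]2O[C@@H]4C1 | intermediate
32 | (R)-2-hydroxyoctanoic acid | CCCCCC[C@@H](O)C(=O)O | starting material
33 | tert-butyldimethylsilyl (R)-2-(tert-butyldimethylsilyloxy)octanoate | CCCCCC[C@@H](O[Si](C)(C)C(C)(C)C)C(=O)O[Si](C)(C)C(C)(C)C | intermediate
34 | (R)-2-(tert-butyldimethylsilyloxy)octanoic acid | CCCCCC[C@@H](O[Si](C)(C)C(C)(C)C)C(=O)O | intermediate
35 | silyl-protected target | C=C1CC[C@H](OC(C)=O)[C@@]2(C)OC[C@@H](C)[C@H]3C[C@H](C)[C@H](OC(=O)[C@H](O[Si](C)(C)C(C)(C)C)CCCCCC)[C@H]4[C@@H]3[C@H]2O[C@@H]4C1 | intermediate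
36 | CNP0132024.3 | C=C1CC[C@H](OC(C)=O)[C@@]2(C)OC[C@@H](C)[C@H]3C[C@H](C)[C@H](OC(=O)[C@H](O)CCCCCC)[C@H]4[C@@H]3[C@H]2O[C@@H]4C1 | target

**Step count and risks**

Total step count: 27. Longest linear sequence: 26 steps (steps 1–24, 26, 27); step 25 is the one-step side branch.

Steps most likely to fail:

1. Step 20. After epoxidation the developing C3 cation may be captured transannularly by the C7=C19 alkene, or the peracid may also attack that alkene, faster than the tethered C16 hydroxyl closes the seven-membered ring. The fallback closes the oxepane by displacement at the primary carbon instead. It sets out from 24: mCPBA epoxidises the C3=C4 bond with both silyl ethers in place to give bis-silyl epoxide F1; dilute HClO4 in THF/H2O at 0 °C opens it at the tertiary C3 with inversion to the 3,4-anti diol F2; Ac2O/DMAP acetylates only the secondary C4 hydroxyl to give hydroxy acetate F3; CSA in MeOH removes the primary silyl ether to give diol monoacetate F4; Tf2O with 2,6-di-tert-butylpyridine at −78 °C triflates the primary C16 hydroxyl, and the tertiary C3 hydroxyl displaces the triflate to close the oxepane. The fallback comes back to the route at 28.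

2. Step 16. The hindered tertiary hydroxyl may add too slowly to the gold-activated alkyne, so that alkyne hydration or hydrolysis and isomerisation of the exocyclic enol ether take over. The fallback makes the same enol ether by methylenation of a lactone. It sets out from 18: BF3·OEt2-mediated addition of 1-(tert-butyldimethylsilyloxy)-1-methoxyethene to the oxocarbenium ion gives the C9 acetic ester F5; OsO4/NaIO4 cleavage gives keto ester F6; CH2=CHMgBr with MgBr2·OEt2 at −78 °C adds to the chelated ketone only and gives hydroxy ester F7; NaH in THF closes the seven-membered lactone F8; Cp2TiMe2 in toluene at 65 °C methylenates the lactone carbonyl. The fallback comes back to the route at 22.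

3. Step 17. The tertiary allylic enol ether may ionise or eliminate (cleavage of the C3–O bond without C5–C6 bond formation) faster than it rearranges. The fallback closes the nine-membered ring by metathesis. It sets out from 20: Ph3P=CH2 converts the C3 ketone into isopropenyl alkyne F9; Ph3PAuNTf2-catalysed hydration of the alkyne in MeOH/H2O gives methyl ketone F10; kinetic deprotonation of the methyl group with LiN(iPr)2 at −78 °C and alkylation with allyl bromide gives dienone F11; ring-closing metathesis with second-generation Grubbs catalyst, RuCl2(=CHPh)(H2IMes)(PCy3), in dilute CH2Cl2 forms the Z-C3=C4 bond. The fallback comes back to the route at 23.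

Further compounds

F1 | step 20 | 3,4-epoxide of bis-silyl diene 24 | CC(C)(C)[Si](C)(C)OC[C@@H](C)[C@H]1C[C@H](C)[C@@H](O[Si](C)(C)C(C)(C)C)[C@@H]2[C@H]3CC(=C)CC[C@@H]4O[C@]4(C)[C@H](O3)[C@H]12
F2 | step 20 | (3R,4S)-3,4-diol (bis-silyl ether) | CC(C)(C)[Si](C)(C)OC[C@@H](C)[C@H]1C[C@H](C)[C@@H](O[Si](C)(C)C(C)(C)C)[C@@H]2[C@H]3CC(=C)CC[C@H](O)[C@@](C)(O)[C@H](O3)[C@H]12
F3 | step 20 | C4 acetate of F2 | CC(C)(C)[Si](C)(C)OC[C@@H](C)[C@H]1C[C@H](C)[C@@H](O[Si](C)(C)C(C)(C)C)[C@@H]2[C@H]3CC(=C)CC[C@H](OC(C)=O)[C@@](C)(O)[C@H](O3)[C@H]12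
F4 | step 20 | C16 alcohol of F3 (C3 tertiary alcohol, C4 acetate) | OC[C@@H](C)[C@H]1C[C@H](C)[C@@H](O[Si](C)(C)C(C)(C)C)[C@@H]2[C@H]3CC(=C)CC[C@H](OC(C)=O)[C@@](C)(O)[C@H](O3)[C@H]12
F5 | step 16 | C9 methyl acetate tetrahydrofuran | CC(C)(C)[Si](C)(C)OC[C@@H](C)[C@H]1C[C@H](C)[C@@H](O[Si](C)(C)C(C)(C)C)[C@@H]2[C@@H](CC(=O)OC)O[C@@H](/C(C)=C/C)[C@H]12
F6 | step 16 | keto ester (C3 methyl ketone) | CC(C)(C)[Si](C)(C)OC[C@@H](C)[C@H]1C[C@H](C)[C@@H](O[Si](C)(C)C(C)(C)C)[C@@H]2[C@@H](CC(=O)OC)O[C@@H](C(C)=O)[C@H]12
F7 | step 16 | (3R)-tertiary hydroxy ester | CC(C)(C)[Si](C)(C)OC[C@@H](C)[C@H]1C[C@H](C)[C@@H](O[Si](C)(C)C(C)(C)C)[C@@H]2[C@@H](CC(=O)OC)O[C@@H]([C@](C)(O)C=C)[C@H]12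
F8 | step 16 | bridged seven-membered lactone (1,4-dioxepan-2-one) | CC(C)(C)[Si](C)(C)OC[C@@H](C)[C@H]1C[C@H](C)[C@@H](O[Si](C)(C)C(C)(C)C)[C@@H]2[C@H]3CC(=O)O[C@](C)(C=C)[C@H](O3)[C@H]12
F9 | step 17 | C2-isopropenyl C9-propargyl tetrahydrofuran | CC(C)(C)[Si](C)(C)OC[C@@H](C)[C@H]1C[C@H](C)[C@@H](O[Si](C)(C)C(C)(C)C)[C@@H]2[C@@H](CC#C)O[C@@H](C(C)=C)[C@H]12
F10 | step 17 | C7 methyl ketone | CC(C)(C)[Si](C)(C)OC[C@@H](C)[C@H]1C[C@H](C)[C@@H](O[Si](C)(C)C(C)(C)C)[C@@H]2[C@@H](CC(C)=O)O[C@@H](C(C)=C)[C@H]12
F11 | step 17 | dienone for ring-closing metathesis | CC(C)(C)[Si](C)(C)OC[C@@H](C)[C@H]1C[C@H](C)[C@@H](O[Si](C)(C)C(C)(C)C)[C@@H]2[C@@H](CC(=O)CCC=C)O[C@@H](C(C)=C)[C@H]12
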